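A small charge, 0.019 M of starting material against 1.20 equiv of reagent in the second phase, and within hours the alder readings stop moving.

common to all: starting material 0.019 M
- alder: reagent in the second phase 1.2 equiv; temperature 0 °C; the very flask that is asked about, followed so far
- oak: reagent in the second phase 1.8 equiv; temperature −15 °C; run made earlier
- flask: reagent in the second phase 1.20 equiv; temperature 0 °C; time 20 h; volume of the second phase over the first 0.25

| run | time / h | target / % | starting material / % |
|---|---|---|---|
| alder | 1.00 | 30 | 33 |
| alder | 3.00 | 28 | 19 |
| alder | 6.00 | 23 | 16 |
| alder | 8.00 | 28 | 18 |
| alder | 12.0 | 21 | 17 |
| oak | 0.200 | 16 | 56 |
| oak | 0.417 | 19 | 50 |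
| oak | 0.833 | 22 | 30 |
| oak | 1.33 | 12 | 21 |
| oak | 3.00 | 9 | 5 |

(readings scatter by 2 percentage points)

- in the second phase: reagent in the second phase; everything else is in the first
- charges count per volume of the first phase; a concentration in a rate is the amount of a species over the volume of its own phase; every rate counts per litre of the first phase
- what is taken out of target is counted as made
- candidate steps: reagent in the reaction phase <-> reagent in the second phase; starting material + reagent in the reaction phase -> target; reagent in the reaction phase + target -> over-reacted product; starting material <-> dormant form; 2 reagent in the reaction phase -> self-condensation product; target <-> isomer of the product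
- the earlier runs hold the two phases in the same ratio of volumes as the flask asked about
- additions bring no volume worth counting

- north-east: change nothing and wait 6.0 h more
- north-west: at 20 h raise the temperature by 25 K, then wait 6.0 h
- east: at 20 h take out 90 % of the target then present, then wait 6.0 h
- south-east: at 20 h add starting material, 50.0 % of the amount charged, then wait 6.0 h

1. target, in percent of the starting material first charged, at 20 h
2. the remedy with the largest gain of target, or "none" below 2 percentage points (north-east / north-west / east / south-east / none)
3. target present, with what was taken out counted in, in percent of the starting material first charged, after north-west
4. target present, with what was taken out counted in, in percent of the starting material first charged, after south-east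

From 3.00 h on, the alder readings stand flat, with starting material averaging 17.5 % and target 25.0 %. So assume that the 1.20 equiv of reagent has been used, the reagent being the limiting reagent, and audit the bill. Each reacted starting material paid one reagent, and each over-reacted product paid a second. Setting aside what self-condensation takes, you can therefore count what stays unpaid a second time:

pool = 2 × reacted fraction − reagent equivalents

You need the dormant share to get the reacted fraction. Oak's first reading, at 0.200 h, is short of the charge, and if that whole gap is dormant form, with the same ratio at −15 °C as at 0 °C, then:

dormant over free = 0.500
reacted fraction = 73.8 %
pool = 27.5 %

That is little more than target, so nothing seems hidden. But the objection is plain: oak's target had already begun to go on. Put the first answer back in. In alder, the first round leaves 1.95 of reacted material past target for each target. Scaling that by target over starting material, oak's ratio against alder's, gives: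

already gone on in oak = 6.24 %
dormant over free = 0.389
reacted fraction = 75.7 %
pool = 31.4 %

This is the pool: target and isomer of the product together, what the reagent bill allows. It stands 6.4 percentage points above target. Is that scatter? Through the doubled mean of the starting material readings the pool carries about 2.8 points, so the gap stands above that scatter, though thinly.

I commit to 25.0 % of target at 20 h. If target and isomer of the product keep their split after east takes out 90 % of the target, the pool gives:

further target = hidden share × share taken × target / pool = 4.6 points

That is more than the margin of 2 points, so east is my pick. South-east I hold at 25.0 %, the bill assuming no reagent to pay for it. Oak differs from alder in both reagent and temperature, so I put no direction on heat and leave north-west between 25.0 % and the pool.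

The forecast says 25 %, best none, 25 % after north-west and 25.5 % after south-east, on the ground that “With no reagent, nothing moves”. We part on the remedy.

The flask gives 25.2 %, and best is north-west, gaining 11 points against 7.4 points for east, 0 points for north-east and 0 points for south-east. Target is 36.7 % after north-west and 25.2 % after south-east.

    reagent in the reaction phase ⇌ reagent in the second phase, rate k1*([reagent in the reaction phase] - [reagent in the second phase]/K1) per volume of the first phase (partition coefficient = 56.0, kL = 0.270 min⁻¹)
    starting material + reagent in the reaction phase → target (k = 160 L mol⁻¹ min⁻¹, Ea = 52.0 kJ mol⁻¹)
    reagent in the reaction phase + target → over-reacted product (k = 140 L mol⁻¹ min⁻¹, Ea = 40.0 kJ mol⁻¹)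
    starting material ⇌ dormant form (K = 0.420, k = 1.30 min⁻¹, Ea = 78.0 kJ mol⁻¹, ΔH = 4.00 kJ mol⁻¹)
    2 reagent in the reaction phase → self-condensation product (k = 69.0 L mol⁻¹ min⁻¹, Ea = 37.0 kJ mol⁻¹)
    target ⇌ isomer of the product (K = 0.480, k = 0.120 min⁻¹, Ea = 70.0 kJ mol⁻¹, ΔH = −88.0 kJ mol⁻¹)
    (constants at 0 °C)

Reckon the pool again from the state of the flask at 20.0 h: reagent in the second phase is at 0 %, and starting material 15.3 % with dormant form 6.44 % gives 36.5 %. Target 25.2 % plus isomer of the product 12.1 % comes to 37.3 %, and north-west ends at 36.7 %. The neighbouring flask, kept at 25 °C, holds at 20.0 h reagent in the second phase 0 %, starting material 14.2 % and dormant form 6.91 %, so its pool is 37.8 %. That neighbouring flask stands at target 37.2 % with isomer of the product 0.693 %.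

The readings stem from a simulated flask from invented constants, noise included.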